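**Retrosynthetic overview**

1. Ring numbering used throughout: C1 = ring C=O, C2 = alkene carbon bearing CH2O, C3 = ring CH=, C4 = CH2, C5 = stereocentre, C6 = CH2. Last disconnections: both isobutyrates (bis-acylation of a triol) and the skipped-diene side chain (ruthenium-catalysed alkene–alkyne coupling of a C5-ethynyl cyclohexenone with (R)-2-methylpent-4-ene-1,2-diol, made from (S)-2-methylglycidol).
2. Key disconnection C1–C6: the cyclohexenone is the hydroacylation isomer of an achiral, acyclic (2Z)-2,5-dienal. A rhodium-catalysed enantioselective intramolecular hydroacylation closes the only ring, creates the enone and sets C5 in one operation.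
3. Enabling feature: C1 is an acyl carbon held cis to C4 by the C2=C3 olefin, and C5 is a CH flanked by the ring methylenes C4 and C6. C5–H/C6–C1 is therefore the formal adduct of a formyl C–H across a 1,1-disubstituted C5=C6 alkene lying 1,6 to C1.
4. The dienal comes from prop-2-yn-1-ol and a 2-substituted allyl chloride: copper-catalysed allylation, hydroxyl-directed trans-hydrostannation (fixes the Z olefin), tin–lithium exchange and formylation.
5. Ring order: one carbocycle only, the cyclohexenone, formed in step 6; side chain and esters follow.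

Key step: step 6

Remark on the chemistry: the sense of induction of the rhodium/(R)-DTBM-SEGPHOS catalyst in step 6 is assumed to give (R)-C5; should it prove opposite, the (S)-ligand is used and nothing else changes.

**Route**

Step 1
Reactants: 1 3-chloro-2-(chloromethyl)prop-1-ene; 2 (4-methoxyphenyl)methanol
Product: 4 1-({[2-(chloromethyl)prop-2-en-1-yl]oxy}methyl)-4-methoxybenzene, via sodium (4-methoxyphenyl)methanolate 3 (not isolated)
Conditions: NaH (1.0 equiv), THF, 0 °C; then 1 (3 equiv), 0 °C to rt
Reagents that add atoms: sodium hydride, [Na+].[H-] (sodium appears only in intermediate 3)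
Why: Williamson ether synthesis on a symmetrical bis-allylic dichloride, where the excess of 1 should suppress the bis-ether and SN2 and SN2' attack lead to the same product.

Step 2
Reactants: 4 1-({[2-(chloromethyl)prop-2-en-1-yl]oxy}methyl)-4-methoxybenzene; 5 prop-2-yn-1-ol
Product: 6 5-{[(4-methoxybenzyl)oxy]methyl}hex-5-en-2-yn-1-ol
Conditions: CuI (10 mol%), K2CO3 (1.5 equiv), n-Bu4NCl (1 equiv), DMF, rt
Reagents that add atoms: none
Why: copper-catalysed allylation of a terminal alkyne (copper acetylide plus allylic chloride) should give the skipped enyne without protection of the hydroxyl, and the two allyl termini of 4 are constitutionally equivalent so no regiochemical issue arises.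

Step 3
Reactants: 6 5-{[(4-methoxybenzyl)oxy]methyl}hex-5-en-2-yn-1-ol
Product: 7 (2Z)-5-{[(4-methoxybenzyl)oxy]methyl}-2-(tributylstannyl)hexa-2,5-dien-1-ol
Conditions: Bu3SnH (1.1 equiv), [(C5Me5)RuCl]4 (1.5 mol%), CH2Cl2, rt
Reagents that add atoms: tributylstannane, CCCC[SnH](CCCC)CCCC
Why: ruthenium-catalysed trans-hydrostannation of a propargylic alcohol, in which hydrogen bonding of the hydroxyl to the chloride ligand should steer tin to the proximal alkyne carbon and the anti addition places tin cis to the C4 chain, fixing the olefin geometry that the ring closure needs.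

Step 4
Reactants: 7 (2Z)-5-{[(4-methoxybenzyl)oxy]methyl}-2-(tributylstannyl)hexa-2,5-dien-1-ol
Product: 9 (2Z)-2-(hydroxymethyl)-5-{[(4-methoxybenzyl)oxy]methyl}hexa-2,5-dienal, via dilithio vinyl alkoxide 8 (not isolated)
Conditions: n-BuLi (2.2 equiv), THF, −78 to −30 °C; DMF (3 equiv), −78 °C; aq. NH4Cl
Reagents that add atoms: n-butyllithium, [Li]CCCC (lithium appears only in intermediate 8); N,N-dimethylformamide, CN(C)C=O
Why: tin–lithium exchange followed by Bouveault-type formylation of a configurationally stable vinyllithium should proceed with retention, so the formyl group ends up cis to the allylic chain; running it on the lithium alkoxide avoids the O-to-C silyl shift (retro-Brook) and the β-elimination open to an O-protected 2-lithioallyl ether.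

Step 5
Reactants: 9 (2Z)-2-(hydroxymethyl)-5-{[(4-methoxybenzyl)oxy]methyl}hexa-2,5-dienal
Product: 10 (2Z)-2-({[tert-butyl(dimethyl)silyl]oxy}methyl)-5-{[(4-methoxybenzyl)oxy]methyl}hexa-2,5-dienal
Conditions: TBSCl (1.2 equiv), imidazole (2 equiv), CH2Cl2, 0 °C
Reagents that add atoms: tert-butyl(chloro)dimethylsilane, CC(C)(C)[Si](C)(C)Cl
Why: silylation of a primary alcohol with a silyl chloride and imidazole at low temperature should leave the Z-enal geometry and the skipped diene untouched.

Step 6
Reactants: 10 (2Z)-2-({[tert-butyl(dimethyl)silyl]oxy}methyl)-5-{[(4-methoxybenzyl)oxy]methyl}hexa-2,5-dienal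
Product: 11 (5R)-2-({[tert-butyl(dimethyl)silyl]oxy}methyl)-5-{[(4-methoxybenzyl)oxy]methyl}cyclohex-2-en-1-one
Conditions: [Rh(cod)Cl]2 (2.5 mol%), (R)-DTBM-SEGPHOS (5.5 mol%), NaB[3,5-(CF3)2C6H3]4 (5 mol%), degassed THF, 60 °C
Reagents that add atoms: none
Why: Proposed new method: the cationic monovalent rhodium–bisphosphine complex should add oxidatively into the formyl C–H bond of 10, the Z-configured C2=C3 olefin then holds the 1,1-disubstituted C5=C6 alkene over the metal, anti-Markovnikov migratory insertion of that alkene into Rh–H (hydrogen to C5) gives a seven-membered acyl alkyl rhodacycle and reductive elimination forms the C1–C6 bond, so that an achiral acyclic dienal is isomerized into the enone without any reagent. The closest known reaction type is the rhodium-catalysed enantioselective endo-hydroacylation of ortho-(2-substituted allyl)benzaldehydes to 3-substituted 3,4-dihydronaphthalen-1(2H)-ones, and the new element is that a cis olefin (a 2-allyl enal) takes the place of the arene tether. The ring closes in the 6-endo-trig mode (acyl carbon to the terminal alkene carbon), the 5-exo alternative requiring a tertiary alkyl rhodium and a quaternary carbon. The only new stereocentre, C5, is set by the chiral bisphosphine, which selects the enantiotopic alkene face in the hydride insertion. The step needs endo regioselectivity and must outrun decarbonylation, migration of the C5=C6 alkene into conjugation and Z-to-E isomerization of the enal; the cis arrangement of formyl group and allyl chain fixed in step 3, the 1,1-disubstitution of the alkene and the non-coordinating counterion are what should secure this.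

Step 7
Reactants: 11 (5R)-2-({[tert-butyl(dimethyl)silyl]oxy}methyl)-5-{[(4-methoxybenzyl)oxy]methyl}cyclohex-2-en-1-one
Product: 12 (5R)-2-({[tert-butyl(dimethyl)silyl]oxy}methyl)-5-(hydroxymethyl)cyclohex-2-en-1-one
Conditions: DDQ (1.3 equiv), CH2Cl2/pH 7 buffer (10:1), 0 °C to rt
Reagents that add atoms: none
Why: oxidative cleavage of the 4-methoxybenzyl ether by DDQ (hydride abstraction, then hydrolysis of the oxocarbenium ion) should leave the silyl ether, the enone and the C5 stereocentre untouched.

Step 8
Reactants: 12 (5R)-2-({[tert-butyl(dimethyl)silyl]oxy}methyl)-5-(hydroxymethyl)cyclohex-2-en-1-one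
Product: 13 (1R)-4-({[tert-butyl(dimethyl)silyl]oxy}methyl)-5-oxocyclohex-3-ene-1-carbaldehyde
Conditions: Dess–Martin periodinane (1.3 equiv), CH2Cl2, 0 °C to rt; crude product used at once
Reagents that add atoms: none
Why: Dess–Martin oxidation is fast and near-neutral, so the α-stereocentre of the new aldehyde should survive.

Step 9
Reactants: 13 (1R)-4-({[tert-butyl(dimethyl)silyl]oxy}methyl)-5-oxocyclohex-3-ene-1-carbaldehyde
Product: 14 (5R)-2-({[tert-butyl(dimethyl)silyl]oxy}methyl)-5-ethynylcyclohex-2-en-1-one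
Conditions: dimethyl (1-diazo-2-oxopropyl)phosphonate (1.3 equiv), K2CO3 (2 equiv), MeOH, 0 °C
Reagents that add atoms: dimethyl (1-diazo-2-oxopropyl)phosphonate, COP(=O)(OC)C(=[N+]=[N-])C(C)=O
Why: Seyferth–Gilbert homologation in the Ohira–Bestmann variant should convert the aldehyde, far more electrophilic than the enone carbonyl, into the terminal alkyne through a vinylidene carbene 1,2-hydrogen shift under mild carbonate conditions that normally preserve α-stereocentres.

Step 10
Reactants: 15 [(2S)-2-methyloxiran-2-yl]methanol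
Product: 16 (2R)-2-methylpent-4-ene-1,2-diol
Conditions: CH2=CHMgBr (2.5 equiv), CuI (10 mol%), THF, −30 to 0 °C; aq. NH4Cl
Reagents that add atoms: vinylmagnesium bromide, C=C[Mg]Br
Why: copper-catalysed Grignard opening of the epoxide at its unsubstituted CH2 carbon (SN2) does not touch the quaternary carbinol centre, the change of descriptor from S to R being only a change of CIP ranking.

Step 11
Reactants: 14 (5R)-2-({[tert-butyl(dimethyl)silyl]oxy}methyl)-5-ethynylcyclohex-2-en-1-one; 16 (2R)-2-methylpent-4-ene-1,2-diol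
Product: 17 (5R)-2-({[tert-butyl(dimethyl)silyl]oxy}methyl)-5-[(4E,6R)-6,7-dihydroxy-6-methylhepta-1,4-dien-2-yl]cyclohex-2-en-1-one
Conditions: [(C5H5)Ru(MeCN)3]PF6 (10 mol%), 16 (1.5 equiv), acetone, rt
Reagents that add atoms: none
Why: ruthenium-catalysed alkene–alkyne coupling (formal Alder-ene reaction) via a ruthenacyclopentene should join the terminal alkene carbon of 16 to the internal alkyne carbon of 14, the α-branched propargylic carbon favouring the branched 1,1-disubstituted isomer and β-hydride elimination giving the E olefin; neither stereocentre is touched.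

Step 12
Reactants: 17 (5R)-2-({[tert-butyl(dimethyl)silyl]oxy}methyl)-5-[(4E,6R)-6,7-dihydroxy-6-methylhepta-1,4-dien-2-yl]cyclohex-2-en-1-one
Product: 18 (5R)-5-[(4E,6R)-6,7-dihydroxy-6-methylhepta-1,4-dien-2-yl]-2-(hydroxymethyl)cyclohex-2-en-1-one
Conditions: HF·pyridine, pyridine, THF, 0 °C to rt
Reagents that add atoms: none
Why: buffered fluoride-mediated desilylation should remove the primary silyl ether without acid- or base-induced damage to the hydroxymethyl enone or the tertiary allylic alcohol.

Step 13
Reactants: 18 (5R)-5-[(4E,6R)-6,7-dihydroxy-6-methylhepta-1,4-dien-2-yl]-2-(hydroxymethyl)cyclohex-2-en-1-one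
Product: 19 (2R,3E)-2-hydroxy-2-methyl-6-[(1R)-4-{[(2-methylpropanoyl)oxy]methyl}-5-oxocyclohex-3-en-1-yl]hepta-3,6-dien-1-yl 2-methylpropanoate
Conditions: i-PrCOCl (2.3 equiv), pyridine (6 equiv), CH2Cl2, −20 to 0 °C
Reagents that add atoms: 2-methylpropanoyl chloride, CC(C)C(Cl)=O
Why: acylation with an acid chloride and pyridine should esterify the two primary hydroxyls and leave the hindered tertiary allylic alcohol free (steric chemoselectivity), and no strongly nucleophilic catalyst is present that could attack the new Morita–Baylis–Hillman-type allylic ester.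

**Compound list**

1 | 3-chloro-2-(chloromethyl)prop-1-ene | C=C(CCl)CCl | starting material
2 | (4-methoxyphenyl)methanol | COc1ccc(CO)cc1 | starting material
3 | sodium (4-methoxyphenyl)methanolate | [Na+].COc1ccc(C[O-])cc1 | intermediate
4 | 1-({[2-(chloromethyl)prop-2-en-1-yl]oxy}methyl)-4-methoxybenzene | COc1ccc(COCC(=C)CCl)cc1 | intermediate
5 | prop-2-yn-1-ol | OCC#C | starting material
6 | 5-{[(4-methoxybenzyl)oxy]methyl}hex-5-en-2-yn-1-ol | OCC#CCC(=C)COCc1ccc(OC)cc1 | intermediate
7 | (2Z)-5-{[(4-methoxybenzyl)oxy]methyl}-2-(tributylstannyl)hexa-2,5-dien-1-ol | OC/C(=C/CC(=C)COCc1ccc(OC)cc1)[Sn](CCCC)(CCCC)CCCC | intermediate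
8 | lithium (2E)-2-lithio-5-{[(4-methoxybenzyl)oxy]methyl}hexa-2,5-dien-1-olate (same geometry as 7; the descriptor changes with the CIP rank of lithium) | [Li]OC/C([Li])=C/CC(=C)COCc1ccc(OC)cc1 | intermediate
9 | (2Z)-2-(hydroxymethyl)-5-{[(4-methoxybenzyl)oxy]methyl}hexa-2,5-dienal | O=C/C(CO)=C\CC(=C)COCc1ccc(OC)cc1 | intermediate
10 | (2Z)-2-({[tert-butyl(dimethyl)silyl]oxy}methyl)-5-{[(4-methoxybenzyl)oxy]methyl}hexa-2,5-dienal | O=C/C(CO[Si](C)(C)C(C)(C)C)=C\CC(=C)COCc1ccc(OC)cc1 | intermediate
11 | (5R)-2-({[tert-butyl(dimethyl)silyl]oxy}methyl)-5-{[(4-methoxybenzyl)oxy]methyl}cyclohex-2-en-1-one | COc1ccc(COC[C@@H]2CC=C(CO[Si](C)(C)C(C)(C)C)C(=O)C2)cc1 | intermediate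
12 | (5R)-2-({[tert-butyl(dimethyl)silyl]oxy}methyl)-5-(hydroxymethyl)cyclohex-2-en-1-one | OC[C@@H]1CC=C(CO[Si](C)(C)C(C)(C)C)C(=O)C1 | intermediate
13 | (1R)-4-({[tert-butyl(dimethyl)silyl]oxy}methyl)-5-oxocyclohex-3-ene-1-carbaldehyde | O=C[C@@H]1CC=C(CO[Si](C)(C)C(C)(C)C)C(=O)C1 | intermediate
14 | (5R)-2-({[tert-butyl(dimethyl)silyl]oxy}methyl)-5-ethynylcyclohex-2-en-1-one | C#C[C@@H]1CC=C(CO[Si](C)(C)C(C)(C)C)C(=O)C1 | intermediate
15 | [(2S)-2-methyloxiran-2-yl]methanol ((S)-2-methylglycidol) | C[C@]1(CO)CO1 | starting material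
16 | (2R)-2-methylpent-4-ene-1,2-diol | C=CC[C@@](C)(O)CO | intermediate
17 | (5R)-2-({[tert-butyl(dimethyl)silyl]oxy}methyl)-5-[(4E,6R)-6,7-dihydroxy-6-methylhepta-1,4-dien-2-yl]cyclohex-2-en-1-one | C=C(C/C=C/[C@@](C)(O)CO)[C@@H]1CC=C(CO[Si](C)(C)C(C)(C)C)C(=O)C1 | intermediate
18 | (5R)-5-[(4E,6R)-6,7-dihydroxy-6-methylhepta-1,4-dien-2-yl]-2-(hydroxymethyl)cyclohex-2-en-1-one | C=C(C/C=C/[C@@](C)(O)CO)[C@@H]1CC=C(CO)C(=O)C1 | intermediate
19 | (2R,3E)-2-hydroxy-2-methyl-6-[(1R)-4-{[(2-methylpropanoyl)oxy]methyl}-5-oxocyclohex-3-en-1-yl]hepta-3,6-dien-1-yl 2-methylpropanoate | C=C(C/C=C/[C@@](C)(O)COC(=O)C(C)C)[C@@H]1CC=C(COC(=O)C(C)C)C(=O)C1 | target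

**Step count**

Total: 13 steps. Longest linear sequence: 12 steps (steps 1–9 and 11–13); step 10 is a one-step side branch.

**Three steps most likely to fail**

Step 6 (bears the label). What may go wrong: decarbonylation of the acyl rhodium hydride, migration of the C5=C6 alkene into conjugation, Z-to-E isomerization of the enal before ring closure, or poor facial discrimination between the CH2O and CH2 substituents of the alkene. The fallback uses known chemistry and a different logic: C5 is set by alkylation of a chiral oxazolidinone enolate, and the ring is closed at C2=C3 by olefin metathesis. It sets out from prop-2-yn-1-ol 5 and comes back at alcohol 12. Markovnikov hydroiodination of 5 (NaI, Me3SiCl, H2O, MeCN) gives 2-iodoprop-2-en-1-ol F1. Silylation (TBSCl, imidazole) gives tert-butyl[(2-iodoprop-2-en-1-yl)oxy]dimethylsilane F2. Iodine–lithium exchange (t-BuLi, Et2O, −78 °C, kept cold to forestall the O-to-C silyl shift) gives tert-butyl[(2-lithioprop-2-en-1-yl)oxy]dimethylsilane F3, used at once. In parallel, commercial (4S)-4-benzyl-3-(pent-4-enoyl)-1,3-oxazolidin-2-one is alkylated (NaN(SiMe3)2, THF, −78 °C; tert-butyl bromoacetate) on the face away from the benzyl group to give tert-butyl (3R)-3-{[(4S)-4-benzyl-2-oxo-1,3-oxazolidin-3-yl]carbonyl}hex-5-enoate F4. LiBH4 (THF, 1 equiv H2O, 0 °C) removes the auxiliary to give tert-butyl (3R)-3-(hydroxymethyl)hex-5-enoate F5. Acid-catalysed lactonization (p-TsOH cat., toluene, 60 °C) gives (4R)-4-(prop-2-en-1-yl)oxolan-2-one F6. Mono-addition of F3 to F6 (−78 °C, aq. NH4Cl) gives (5R)-2-({[tert-butyl(dimethyl)silyl]oxy}methyl)-5-(hydroxymethyl)octa-1,7-dien-3-one F7. Ring-closing metathesis with the second-generation Hoveyda–Grubbs catalyst (CH2Cl2, 40 °C) then gives 12, and steps 8–13 follow unchanged.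

Step 9. What may go wrong: methoxide-induced damage of the hydroxymethyl-type enone (conjugate addition followed by loss of the silyloxy group) during the carbonate/methanol homologation, on top of epimerization next to the formyl group. The fallback takes the ring carbonyl out of play while the alkyne is made; it sets out from alcohol 12 and comes back at alkyne 14. Luche reduction of 12 (NaBH4, CeCl3·7H2O, MeOH, −78 °C) gives (5R)-2-({[tert-butyl(dimethyl)silyl]oxy}methyl)-5-(hydroxymethyl)cyclohex-2-en-1-ol F8 as a mixture of C1 epimers, which is of no consequence. TEMPO (cat.) with PhI(OAc)2 in CH2Cl2 oxidizes only the primary alcohol to (1R)-4-({[tert-butyl(dimethyl)silyl]oxy}methyl)-5-hydroxycyclohex-3-ene-1-carbaldehyde F9. Ohira–Bestmann homologation (same reagent, K2CO3, MeOH, 0 °C) gives (5R)-2-({[tert-butyl(dimethyl)silyl]oxy}methyl)-5-ethynylcyclohex-2-en-1-ol F10. Oxidation of the allylic alcohol with MnO2 (CH2Cl2, rt) returns the enone as 14.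

Step 4. What may go wrong: incomplete tin–lithium exchange on the alkoxide, proton transfer from the doubly allylic C4 position to the vinyllithium, and Z-to-E isomerization or oligomerization of the free hydroxy enal during work-up. The fallback replaces the vinyllithium by an acyl palladium species; it sets out from stannane 7 and comes back at silylated enal 10. Iododestannylation of 7 (I2, CH2Cl2, 0 °C) proceeds with retention to (2Z)-2-iodo-5-{[(4-methoxybenzyl)oxy]methyl}hexa-2,5-dien-1-ol F11. Silylation (TBSCl, imidazole, CH2Cl2) gives tert-butyl{[(2Z)-2-iodo-5-{[(4-methoxybenzyl)oxy]methyl}hexa-2,5-dien-1-yl]oxy}dimethylsilane F12. Reductive carbonylation of the vinyl iodide (Pd(PPh3)4 5 mol%, CO 1–3 atm, Bu3SnH added slowly, THF, 50 °C) gives 10 with retention of the olefin geometry; step 5 is then skipped.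

**Further compounds**

F1 | step 6 | 2-iodoprop-2-en-1-ol | OCC(I)=C
F2 | step 6 | tert-butyl[(2-iodoprop-2-en-1-yl)oxy]dimethylsilane | C=C(I)CO[Si](C)(C)C(C)(C)C
F3 | step 6 | tert-butyl[(2-lithioprop-2-en-1-yl)oxy]dimethylsilane | [Li]C(=C)CO[Si](C)(C)C(C)(C)C
F4 | step 6 | tert-butyl (3R)-3-{[(4S)-4-benzyl-2-oxo-1,3-oxazolidin-3-yl]carbonyl}hex-5-enoate | C=CC[C@H](CC(=O)OC(C)(C)C)C(=O)N1[C@@H](Cc2ccccc2)COC1=O
F5 | step 6 | tert-butyl (3R)-3-(hydroxymethyl)hex-5-enoate | C=CC[C@H](CC(=O)OC(C)(C)C)CO
F6 | step 6 | (4R)-4-(prop-2-en-1-yl)oxolan-2-one | C=CC[C@H]1COC(=O)C1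
F7 | step 6 | (5R)-2-({[tert-butyl(dimethyl)silyl]oxy}methyl)-5-(hydroxymethyl)octa-1,7-dien-3-one | C=CC[C@H](CC(=O)C(=C)CO[Si](C)(C)C(C)(C)C)CO
F8 | step 9 | (5R)-2-({[tert-butyl(dimethyl)silyl]oxy}methyl)-5-(hydroxymethyl)cyclohex-2-en-1-ol (C1 epimers) | OC[C@@H]1CC=C(CO[Si](C)(C)C(C)(C)C)C(O)C1
F9 | step 9 | (1R)-4-({[tert-butyl(dimethyl)silyl]oxy}methyl)-5-hydroxycyclohex-3-ene-1-carbaldehyde (C5 epimers) | O=C[C@@H]1CC=C(CO[Si](C)(C)C(C)(C)C)C(O)C1
F10 | step 9 | (5R)-2-({[tert-butyl(dimethyl)silyl]oxy}methyl)-5-ethynylcyclohex-2-en-1-ol (C1 epimers) | C#C[C@@H]1CC=C(CO[Si](C)(C)C(C)(C)C)C(O)C1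
F11 | step 4 | (2Z)-2-iodo-5-{[(4-methoxybenzyl)oxy]methyl}hexa-2,5-dien-1-ol | OC/C(I)=C/CC(=C)COCc1ccc(OC)cc1
F12 | step 4 | tert-butyl{[(2Z)-2-iodo-5-{[(4-methoxybenzyl)oxy]methyl}hexa-2,5-dien-1-yl]oxy}dimethylsilane | CC(C)(C)[Si](C)(C)OC/C(I)=C/CC(=C)COCc1ccc(OC)cc1
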